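The route rests on making the C11–C12 bond last (ring B = C5–C10 with C5=C10; lactone ring C = O–C8–C7–C11–C12; C13 = exocyclic CH2). A palladium-catalysed carbonylative lactonisation, a formal (4+1) union of CO with the O8–C8–C7–C11 unit, converts a vinyl triflate at C11 and the free C8 hydroxyl into the trans-fused α-methylene-γ-lactone in one operation. It exploits the homoallylic 1,2-trans relationship of O8 and the C7 two-carbon branch on ring B. The precursor, a 7-(1-triflyloxyvinyl)cyclohexen-8-ol, comes from a catalytic asymmetric Diels–Alder reaction between a citronellal-derived 1-silyloxy diene and a β-boryl enone.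

Key step: step 13

Remark: atoms are numbered as in the 1,10-seco-eudesmane skeleton (C1 = CH2OAc, C4 = side-chain CH–CH3 on C5, C14 = CH2O on C10, C11/C12/C13 = lactone α-carbon, carbonyl and exocyclic methylene); (S)-citronellal of high enantiomeric purity is assumed to be commercial.

Step 1
Reactants: 1 (S)-citronellal
Product: 2 (S)-8,8-dimethoxy-2,6-dimethyloct-2-ene (citronellal dimethyl acetal)
Conditions: HC(OMe)3, MeOH, PPTS (cat.), rt
Reagents that add atoms: trimethyl orthoformate, COC(OC)OC; methanol, CO
Why: Acid-catalysed acetalisation under water-scavenging conditions masks the aldehyde mildly enough to avoid the carbonyl-ene cyclisation of citronellal and leaves the chiral-pool stereocentre (the future C4) untouched.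

Step 2
Reactants: 2 (S)-8,8-dimethoxy-2,6-dimethyloct-2-ene
Product: 4 (S)-6,6-dimethoxy-4-methylhexan-1-ol, via acetal aldehyde 3 (not isolated)
Conditions: O3, CH2Cl2/MeOH, NaHCO3, −78 °C (Sudan Red 7B end point); then NaBH4, −78 °C → rt
Reagents that add atoms: ozone, [O-][O+]=O
Why: Reductive ozonolysis should work because ozone cleaves the electron-rich trisubstituted alkene far faster than it attacks the acetal C–H, and borohydride reduces the cleavage products in the same flask to the C1 primary alcohol.

Step 3
Reactants: 4 (S)-6,6-dimethoxy-4-methylhexan-1-ol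
Product: 5 (S)-6,6-dimethoxy-4-methylhexyl acetate
Conditions: Ac2O, pyridine, DMAP (cat.), CH2Cl2, 0 °C → rt
Reagents that add atoms: acetic anhydride, CC(=O)OC(C)=O
Why: DMAP-catalysed acetylation installs the C1 acetate, which is carried unchanged to the target.

Step 4
Reactants: 5 (S)-6,6-dimethoxy-4-methylhexyl acetate
Product: 6 (S)-4-methyl-6-oxohexyl acetate
Conditions: AcOH/THF/H2O (3:1:1), 40 °C
Reagents that add atoms: water, O
Why: Acid-catalysed acetal hydrolysis liberates the aldehyde while the primary acetate is stable to aqueous acetic acid and C4, being β to the carbonyl, cannot epimerise.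

Step 5
Reactants: 6 (S)-4-methyl-6-oxohexyl acetate
Product: 7 (4S)-4-methyl-6-(trimethylsilyloxy)hex-5-en-1-yl acetate (E/Z mixture)
Conditions: TMSOTf, Et3N, CH2Cl2, 0 °C
Reagents that add atoms: trimethylsilyl trifluoromethanesulfonate, C[Si](C)(C)OS(=O)(=O)C(F)(F)F
Why: Soft enolisation with a silyl triflate and an amine (silyl enol ether formation) converts the aldehyde into its enol silane without touching the much less acidic acetate.

Step 6
Reactants: 7 (4S)-4-methyl-6-(trimethylsilyloxy)hex-5-en-1-yl acetate; 8 1-(tert-butyldimethylsilyloxy)propan-2-one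
Product: 9 (4S)-7-(tert-butyldimethylsilyloxy)-5-formyl-6-hydroxy-4,6-dimethylheptyl acetate (mixture of diastereomers at the two new centres)
Conditions: TiCl4, CH2Cl2, −78 °C; aq. NaHCO3
Reagents that add atoms: none
Why: In this Mukaiyama aldol addition TiCl4 activates the ketone so that the enol silane adds at the ketone carbon and forges C5–C10, and the two new stereocentres are irrelevant because both are erased in steps 7 and 8.

Step 7
Reactants: 9 (4S)-7-(tert-butyldimethylsilyloxy)-5-formyl-6-hydroxy-4,6-dimethylheptyl acetate
Product: 11 (4S)-7-(tert-butyldimethylsilyloxy)-5-formyl-4,6-dimethylhept-5-en-1-yl acetate (E/Z mixture), via tertiary mesylate 10 (not isolated)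
Conditions: MsCl, Et3N, CH2Cl2, 0 °C → rt
Reagents that add atoms: none
Why: Mesylation of the tertiary alcohol through sulfene followed by E1cB elimination across the acidic C5–H should give only the conjugated enal, whose E/Z ratio is immaterial because the C5=C10 geometry is lost in the next step.

Step 8
Reactants: 11 (4S)-7-(tert-butyldimethylsilyloxy)-5-formyl-4,6-dimethylhept-5-en-1-yl acetate
Product: 12 (4S,5E)-5-[(tert-butyldimethylsilyloxy)methylidene]-6-[(tert-butyldimethylsilyloxy)methyl]-4-methylhept-6-en-1-yl acetate (the 1-silyloxy diene C6=C5–C10=C9)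
Conditions: TBSOTf, Et3N, Et2O, −78 → 0 °C
Reagents that add atoms: tert-butyldimethylsilyl trifluoromethanesulfonate, CC(C)(C)[Si](C)(C)OS(=O)(=O)C(F)(F)F
Why: In this vinylogous soft enolisation (silyl dienol ether formation) O-silylation gives an oxocarbenium ion that should be deprotonated kinetically at the unhindered C9 methyl rather than at the inductively deactivated, silyl-shielded C14 methylene, and the s-trans conformer of the enal delivers the (1E) isomer with the silyloxy group on the outside of the diene.

Step 9
Reactants: 13 but-3-yn-2-one; 14 bis(pinacolato)diboron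
Product: 15 (E)-4-(4,4,5,5-tetramethyl-1,3,2-dioxaborolan-2-yl)but-3-en-2-one
Conditions: CuCl (5 mol %), Xantphos (5 mol %), NaOtBu (10 mol %), MeOH (2 equiv), THF, 0 °C → rt
Reagents that add atoms: none
Why: Copper-catalysed conjugate borylation of the ynone (syn borylcupration, then protonation by methanol) places boron on the terminal carbon cis to the new hydrogen, which gives the E β-boryl enone.

Step 10
Reactants: 12 the 1-silyloxy diene; 15 (E)-4-(4,4,5,5-tetramethyl-1,3,2-dioxaborolan-2-yl)but-3-en-2-one
Product: 16 (4S)-4-[(6S,7S,8R)-7-acetyl-6-(tert-butyldimethylsilyloxy)-10-[(tert-butyldimethylsilyloxy)methyl]-8-(pinacolboryl)cyclohex-5(10)-en-5-yl]pentyl acetate (6-O and 7-acetyl cis, 7-acetyl and 8-B trans)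
Conditions: (R)-3,3-diphenyl-1-(o-tolyl)tetrahydro-1H,3H-pyrrolo[1,2-c][1,3,2]oxazaborole (20 mol %), Tf2NH (17 mol %), CH2Cl2, −78 → −40 °C
Reagents that add atoms: none
Why: In this cationic oxazaborolidine-catalysed enantioselective Diels–Alder reaction the C6 silyloxy donor directs the ortho regiochemistry (C6–C7 and C9–C8 bonds), endo orientation of the coordinated acetyl group sets C6–O and C7–acetyl cis, the E geometry of the dienophile sets C7–acetyl and C8–B trans, and the (R)-catalyst, which binds the s-trans enone through the α-C–H···O contact and shields the Si face at C7, should set the absolute configuration of all three ring stereocentres independently of C4.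

Step 11
Reactants: 16 the Diels–Alder adduct
Product: 17 (4S)-4-[(6S,7S,8R)-6-(tert-butyldimethylsilyloxy)-10-[(tert-butyldimethylsilyloxy)methyl]-8-(pinacolboryl)-7-[1-(trifluoromethylsulfonyloxy)vinyl]cyclohex-5(10)-en-5-yl]pentyl acetate
Conditions: KN(SiMe3)2 (1.1 equiv), THF, −78 °C; then PhNTf2, −78 → −20 °C
Reagents that add atoms: N-phenylbis(trifluoromethanesulfonimide), O=S(=O)(N(c1ccccc1)S(=O)(=O)C(F)(F)F)C(F)(F)F
Why: Kinetic deprotonation of the methyl ketone at its unhindered methyl group and O-triflation of the enolate (enol triflate formation) should give the 1,1-disubstituted vinyl triflate without forming the C7 enolate that could expel the C6 silyloxy group.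

Step 12
Reactants: 17 the boryl vinyl triflate
Product: 18 (4S)-4-[(6S,7S,8R)-6-(tert-butyldimethylsilyloxy)-10-[(tert-butyldimethylsilyloxy)methyl]-8-hydroxy-7-[1-(trifluoromethylsulfonyloxy)vinyl]cyclohex-5(10)-en-5-yl]pentyl acetate
Conditions: NaBO3·4H2O, THF/H2O (1:1), 0 °C → rt
Reagents that add atoms: sodium perborate, [Na+].[Na+].O[B-]1(O)OO[B-](O)(O)OO1
Why: Perborate oxidation of the secondary alkylboronic ester proceeds by 1,2-migration from boron to oxygen with retention, so the C8 hydroxyl appears trans to the C7 branch, and the mild conditions should spare the vinyl triflate and the acetate.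

Step 13
Reactants: 18 the hydroxy vinyl triflate
Product: 19 6,14-bis-O-(tert-butyldimethylsilyl) lactone: the trans-fused α-methylene-γ-butyrolactone (O8–C12(=O)–C11(=C13H2)–C7) on ring B, with the (4S) acetoxypentyl side chain on C5 (6S,7S,8R)
Conditions: Pd(PPh3)4 (10 mol %), CO (1 atm), n-Bu3N, LiCl, MeCN, 65 °C
Reagents that add atoms: carbon monoxide, [C-]#[O+]
Why: Oxidative addition of zerovalent palladium into the C11–OTf bond gives a vinylpalladium species that inserts CO, so that the new C11–C12 bond appears as an acylpalladium held next to the C8 hydroxyl (the alternative order, an alkoxycarbonylpalladium formed from O8 that closes the ring by C11–C12 reductive elimination, leads to the same product). Capture of the acyl group by O8, assisted by the amine base, releases the lactone and regenerates zerovalent palladium, so that the four-atom unit O8–C8–C7–C11 and CO are joined in a formal (4+1) annulation. The closest known reaction type is the palladium-catalysed carbonylative lactonisation of hydroxy vinyl halides and triflates to α-methylene-γ-butyrolactones. Ring C closes as a five-membered ring by 5-exo-trig O-acylation at the acylpalladium carbon, and its trans fusion is inherited from the trans C7 and C8 substituents, which sit diequatorial on the half-chair of ring B. No stereocentre is created and none is at risk, since C7 carries no acidifying group until the lactone exists and the medium is only weakly basic. The step needs chemoselectivity for O8 over O6 and for carbonylation over reduction or carbopalladation: O6 and O14 are silylated, the C5=C10 alkene is tetrasubstituted and inert, and the intramolecular hydroxyl has no external nucleophile to compete with.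

Step 14
Reactants: 19 the bis-silyl lactone
Product: 20 6,14-diol lactone (4S,6S,7R,8R)
Conditions: HF·pyridine, pyridine, THF, 0 °C → rt
Reagents that add atoms: none
Why: Fluoride-mediated desilylation with buffered HF·pyridine should remove both silyl ethers under slightly acidic conditions that leave the acetate, the α-methylene lactone and the allylic alcohol untouched and do not promote translactonisation to O6.

Step 15
Reactants: 20 the diol lactone
Product: 21 CNP0122587.1 (4S,6S,7R,8R)
Conditions: methacryloyl chloride (1.1 equiv), 2,4,6-collidine, CH2Cl2, −78 → −40 °C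
Reagents that add atoms: methacryloyl chloride, C=C(C)C(Cl)=O
Why: In this chemoselective acylation the acid chloride with a hindered pyridine base at low temperature should esterify the unhindered primary allylic C14 hydroxyl much faster than the secondary C6 hydroxyl, which is flanked by C5 with its branched side chain and by the ring-fusion carbon C7.

Compound list
1 | (S)-citronellal | O=CC[C@@H](C)CCC=C(C)C | starting material
2 | (S)-8,8-dimethoxy-2,6-dimethyloct-2-ene | COC(OC)C[C@@H](C)CCC=C(C)C | intermediate
3 | (S)-6,6-dimethoxy-4-methylhexanal (acetal aldehyde, not isolated) | COC(OC)C[C@@H](C)CCC=O | intermediate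
4 | (S)-6,6-dimethoxy-4-methylhexan-1-ol | COC(OC)C[C@@H](C)CCCO | intermediate
5 | (S)-6,6-dimethoxy-4-methylhexyl acetate | COC(OC)C[C@@H](C)CCCOC(C)=O | intermediate
6 | (S)-4-methyl-6-oxohexyl acetate | O=CC[C@@H](C)CCCOC(C)=O | intermediate
7 | (4S)-4-methyl-6-(trimethylsilyloxy)hex-5-en-1-yl acetate (E/Z) | C[Si](C)(C)OC=C[C@@H](C)CCCOC(C)=O | intermediate
8 | 1-(tert-butyldimethylsilyloxy)propan-2-one | CC(=O)CO[Si](C)(C)C(C)(C)C | starting material
9 | (4S)-7-(tert-butyldimethylsilyloxy)-5-formyl-6-hydroxy-4,6-dimethylheptyl acetate (diastereomer mixture) | O=CC(C(C)(O)CO[Si](C)(C)C(C)(C)C)[C@@H](C)CCCOC(C)=O | intermediate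
10 | tertiary mesylate of 9 (not isolated) | O=CC(C(C)(OS(C)(=O)=O)CO[Si](C)(C)C(C)(C)C)[C@@H](C)CCCOC(C)=O | intermediate
11 | (4S)-7-(tert-butyldimethylsilyloxy)-5-formyl-4,6-dimethylhept-5-en-1-yl acetate (E/Z) | O=CC(=C(C)CO[Si](C)(C)C(C)(C)C)[C@@H](C)CCCOC(C)=O | intermediate
12 | (4S,5E)-5-[(tert-butyldimethylsilyloxy)methylidene]-6-[(tert-butyldimethylsilyloxy)methyl]-4-methylhept-6-en-1-yl acetate | C=C(CO[Si](C)(C)C(C)(C)C)/C(=C/O[Si](C)(C)C(C)(C)C)[C@@H](C)CCCOC(C)=O | intermediate
13 | but-3-yn-2-one | CC(=O)C#C | starting material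
14 | bis(pinacolato)diboron | CC1(C)OB(OC1(C)C)B1OC(C)(C)C(C)(C)O1 | starting material
15 | (E)-4-(4,4,5,5-tetramethyl-1,3,2-dioxaborolan-2-yl)but-3-en-2-one | CC(=O)/C=C/B1OC(C)(C)C(C)(C)O1 | intermediate
16 | Diels–Alder adduct: 7-acetyl-8-pinacolboryl-6-silyloxy cyclohexene (6S,7S,8R; 4S side chain) | CC(C)(C)[Si](C)(C)OCC1=C([C@@H](C)CCCOC(C)=O)[C@@H](O[Si](C)(C)C(C)(C)C)[C@@H](C(C)=O)[C@H](B2OC(C)(C)C(C)(C)O2)C1 | intermediate
17 | boryl vinyl triflate (6S,7S,8R) | CC(C)(C)[Si](C)(C)OCC1=C([C@@H](C)CCCOC(C)=O)[C@@H](O[Si](C)(C)C(C)(C)C)[C@@H](C(=C)OS(=O)(=O)C(F)(F)F)[C@H](B2OC(C)(C)C(C)(C)O2)C1 | intermediate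
18 | hydroxy vinyl triflate (6S,7S,8R) | CC(C)(C)[Si](C)(C)OCC1=C([C@@H](C)CCCOC(C)=O)[C@@H](O[Si](C)(C)C(C)(C)C)[C@@H](C(=C)OS(=O)(=O)C(F)(F)F)[C@H](O)C1 | intermediate
19 | 6,14-bis-O-(tert-butyldimethylsilyl) trans-fused α-methylene lactone | CC(C)(C)[Si](C)(C)OCC1=C([C@@H](C)CCCOC(C)=O)[C@@H](O[Si](C)(C)C(C)(C)C)[C@H]2C(=C)C(=O)O[C@@H]2C1 | intermediate
20 | 6,14-diol lactone | OCC1=C([C@@H](C)CCCOC(C)=O)[C@@H](O)[C@H]2C(=C)C(=O)O[C@@H]2C1 | intermediate
21 | CNP0122587.1 | C=C(C)C(=O)OCC1=C([C@@H](C)CCCOC(C)=O)[C@@H](O)[C@H]2C(=C)C(=O)O[C@@H]2C1 | target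

Total step count: 15. Longest linear sequence: 14 steps (steps 1–8 and 10–15; step 9 is the side branch that makes the dienophile).

Steps most likely to fail

Step 10 (facial and endo control in the cycloaddition). The chiral Lewis acid may fail to override the small inherent bias of the C4 stereocentre, the sense of induction rests on a binding model, the acid may protodesilylate the diene, or a stepwise Michael pathway may erode the endo preference. The fallback sets out from diene 12 and returns at ketone 16, and it replaces catalyst control by auxiliary control. Diene 12 is combined under Et2AlCl (CH2Cl2, −78 °C) with the imide dienophile (R)-4-benzyl-3-[(E)-3-(4,4,5,5-tetramethyl-1,3,2-dioxaborolan-2-yl)acryloyl]oxazolidin-2-one F1, made from lithiated (R)-4-benzyloxazolidin-2-one and the corresponding acryloyl chloride. The aluminium-chelated s-cis imide should be attacked on the face opposite the benzyl group, which is the Re face at C7, to give the imide cycloadduct F2. LiSEt (THF, 0 °C) then cleaves the auxiliary to give the S-ethyl thioester F3. Palladium-catalysed coupling with MeZnI (PdCl2(PPh3)2, toluene; Fukuyama coupling) converts this thioester into methyl ketone 16.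

Step 8 (site and geometry control in the dienol ether formation). Deprotonation may occur in part at C14 instead of C9, or the unreactive (1Z) isomer may form. The fallback sets out from enol silane 7 and returns at diene 12; it fixes the exocyclic methylene by a Peterson olefination before the enol ether is made. BF3·OEt2-mediated Mukaiyama addition of 7 to 1-(tert-butyldimethylsilyloxy)-3-(trimethylsilyl)propan-2-one F4 (from methyl (tert-butyldimethylsilyloxy)acetate and Me3SiCH2Li) should give the β-hydroxy silane F5. Acid-induced elimination of trimethylsilanol (cat. H2SO4, THF) then gives the β,γ-unsaturated aldehyde (4S)-5-formyl-4-methyl-6-[(tert-butyldimethylsilyloxy)methyl]hept-6-en-1-yl acetate F6. Its only acidic position is C5, so TBSOTf/Et3N should convert it into 12 by α-deprotonation.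

Step 6 (addition of an aldehyde enol silane to an enolisable ketone). Proton transfer to the ketone, retro-aldol cleavage on work-up or loss of the silyl ether to TiCl4 may keep conversion low. The fallback sets out from 7 and 8 and returns at enal 11; it changes the electrophile from the ketone to its oxocarbenium ion. Ketone 8 is converted (HC(OMe)3, MeOH, PPTS) into the dimethyl ketal 1-(tert-butyldimethylsilyloxy)-2,2-dimethoxypropane F7. TMSOTf-catalysed addition of 7 (5 mol %, CH2Cl2, −78 °C) should give the β-methoxy aldehyde (4S)-7-(tert-butyldimethylsilyloxy)-5-formyl-6-methoxy-4,6-dimethylheptyl acetate F8. DBU (CH2Cl2, rt) then expels methanol by E1cB elimination to give 11 directly, which also removes step 7.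

Further compounds
F1 | step 10 | (R)-4-benzyl-3-[(E)-3-(4,4,5,5-tetramethyl-1,3,2-dioxaborolan-2-yl)acryloyl]oxazolidin-2-one | O=C1OC[C@@H](Cc2ccccc2)N1C(=O)/C=C/B1OC(C)(C)C(C)(C)O1
F2 | step 10 | imide cycloadduct (7-acyl oxazolidinone analogue of 16) | CC(C)(C)[Si](C)(C)OCC1=C([C@@H](C)CCCOC(C)=O)[C@@H](O[Si](C)(C)C(C)(C)C)[C@@H](C(=O)N2[C@H](Cc3ccccc3)COC2=O)[C@H](B2OC(C)(C)C(C)(C)O2)C1
F3 | step 10 | S-ethyl thioester analogue of 16 | CC(C)(C)[Si](C)(C)OCC1=C([C@@H](C)CCCOC(C)=O)[C@@H](O[Si](C)(C)C(C)(C)C)[C@@H](C(=O)SCC)[C@H](B2OC(C)(C)C(C)(C)O2)C1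
F4 | step 8 | 1-(tert-butyldimethylsilyloxy)-3-(trimethylsilyl)propan-2-one | C[Si](C)(C)CC(=O)CO[Si](C)(C)C(C)(C)C
F5 | step 8 | (4S)-7-(tert-butyldimethylsilyloxy)-5-formyl-6-hydroxy-4-methyl-6-[(trimethylsilyl)methyl]heptyl acetate | O=CC(C(O)(C[Si](C)(C)C)CO[Si](C)(C)C(C)(C)C)[C@@H](C)CCCOC(C)=O
F6 | step 8 | (4S)-5-formyl-4-methyl-6-[(tert-butyldimethylsilyloxy)methyl]hept-6-en-1-yl acetate | O=CC(C(=C)CO[Si](C)(C)C(C)(C)C)[C@@H](C)CCCOC(C)=O
F7 | step 6 | 1-(tert-butyldimethylsilyloxy)-2,2-dimethoxypropane | COC(C)(OC)CO[Si](C)(C)C(C)(C)C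
F8 | step 6 | (4S)-7-(tert-butyldimethylsilyloxy)-5-formyl-6-methoxy-4,6-dimethylheptyl acetate | O=CC(C(C)(OC)CO[Si](C)(C)C(C)(C)C)[C@@H](C)CCCOC(C)=O
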